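## Analysis of the target

The target 18 is a flavanone. Benzene ring A is fused through C4a and C8a to the dihydropyranone ring C (O1, C2, C3, C4), and C2 carries the 4-methoxyphenyl ring B. Ring A has no hydrogen left: C5, C6, C7 and C8 each bear a methoxy group, so the C4 carbonyl and O1 both sit between ortho substituents and nothing can be added to ring A late. C2 is the only stereocenter, (S). There is no relative stereochemistry to set, but also no second center to relay from, so the absolute configuration must come from a catalyst. The center is fragile, because C2–O1 is a p-methoxybenzylic aryl ether β to the C4 ketone. Base opens ring C by E1cB (retro-oxa-Michael) and recloses it without memory, and acid can ionise C2–O1 with help from ring B. The difficulty is to close ring C next to a fully substituted, electron-rich ring A without making C2 a reversible or cationic centre; the usual closure of a phenol onto an enone forms C2–O1 in exactly such a reversible step. The plan rests on the para relationship of the oxygens at C5 and C8. Ring A can be carried as a 5,8-quinone, in which C8a is a methoxy-bearing vinylogous ester carbon, β to the C5 carbonyl and to the C4 ketone. A preformed (S)-carbinol oxygen can then attack C8a, so the ring closure makes O1–C8a and touches no bond to C2.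

## Retrosynthetic reasoning

The two O–CH3 bonds at C5 and C8 of 18 are cut first, giving hydroquinone 17, and 17 is taken back by oxidation level to quinone 16. This uncovers the electrophilic form of ring A. Forward, the quinone must be reduced without touching the C4 ketone, and the two phenols methylated without opening ring C.

In 16 the C8a–O1 bond is cut, giving hydroxy quinone 14. The cut is made here and not at C2–O1 because a closure at C2–O1 would create or disturb the stereocenter in the ring-forming step. With C8a–O1 as the last bond of ring C, the stereocenter is an ordinary acyclic secondary alcohol that acts only as a nucleophile. Forward, the hydroxyl must add to the methoxy-bearing carbon beside the acyl group and the methoxy group must leave, before the β-hydroxy ketone can dehydrate.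

Hydroxy quinone 14 is taken back to its silyl ether 13, and 13 to the pentamethoxyphenyl ketone 12 by changing the oxidation level of ring A. The aryl ring of 12 has a mirror plane through the acyl-bearing carbon, so its two para pairs of methoxy groups are equivalent and oxidative demethylation of either pair gives the same quinone. The silyl ether keeps the hydroxyl inert during the oxidation and lets the reactive hydroxy quinone be released only when it is wanted.

In 12 the C4–C4a bond (aryl to carbonyl) is cut, giving pentamethoxybenzene 9 and Weinreb amide 4. The only C–H bond of 9 lies between two methoxy groups, so metalation to aryllithium 10 is unambiguous. The amide stops the addition at the ketone stage, and the cut joins two fragments of similar size.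

Arene 9 is taken back through phenol 8 to the purchased arene 5 by cutting one ring C–O bond. The two free positions of 5 are equivalent, so a single directed metalation followed by oxidation and O-methylation installs the fifth oxygen.

Amide 4 is taken back through silyl ether 3 to hydroxy ester 2, and the C–H bond at the carbinol carbon of 2 is cut to reach β-keto ester 1. This places the origin of C2 in a catalytic asymmetric hydrogenation of a chelating ketone, and the new C–O bond is never broken afterwards.

## Alternatives that were turned down

Alternative 1: The C3=C4 double bond of the cyclic silyl enol ether A1, (2S)-4-(tert-butyldimethylsilyloxy)-5,6,7,8-tetramethoxy-2-(4-methoxyphenyl)-2H-chromene, is cut. This leads to diene A2, an aryl (S)-1-(4-methoxyphenyl)allyl ether whose ring A also carries a 1-silyloxyvinyl group. Forward, a second-generation ruthenium alkylidene metathesis catalyst would join the two terminal alkenes of A2 with loss of their methylene ends, and mild hydrolysis of A1 would give 18.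
- For: all five methoxy groups are present from the start, nothing is oxidised, reduced or methylated after ring closure, and the finished flavanone never meets base. On these points and on step count it is stronger than the chosen plan.
- Against: A2 needs an ether bond between a phenol flanked by an acyl and a methoxy group and a carbon that is both allylic and p-methoxybenzylic. Any substitution there runs through an ion pair or an allyl-metal species, so both configuration and branched-versus-linear regiochemistry are at stake. A2 itself is prone to ionisation and sigmatropic shifts. Ruthenium hydrides formed during metathesis can move the vinyl group into conjugation, which removes the hydrogen at C2 and the stereocenter with it. The enol ether alkene is 1,1-disubstituted and sits on a doubly ortho-substituted ring, so the closure would be slow.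
- In its place the chosen plan makes the C2–O bond by hydrogenation of a ketone and then uses that oxygen only as a nucleophile.

Alternative 2: Two bonds, C3–C4 and O1–C2, are cut at once, leading to the salicylaldehyde dimethyl acetal A4 and 4-methoxystyrene A5. Forward, a chiral Brønsted acid would ionise A4 to a methoxy-substituted ortho-quinone methide, and cycloaddition with A5 would give A3, (2S)-4,5,6,7,8-pentamethoxy-2-(4-methoxyphenyl)chromane, as C4 epimers. The C4 methyl ether must then be taken to the ketone.
- For: this is the most convergent option; ring C, two bonds and the stereocenter arise in one catalytic step from simple pieces, and A4 could come from phenol 8 in two steps. It is clearly stronger on step count.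
- Against: the facial control at C2 depends on a catalyst holding a cationic, fully substituted quinone methide whose phenolic oxygen and methide carbon are both flanked by methoxy groups. A5 polymerises under acid. The C2–O1 bond of A3 is a p-methoxybenzylic aryl ether and can ionise and reclose under the same acid that forms it. The C4 oxidation afterwards must be done on a very electron-rich system.
- In its place the chosen plan offers a stereocenter of secure origin that no later step makes reversible.

Alternative 3: Ring A itself is disconnected at C8–C8a and C4a–C5, leading to dimethyl squarate A8 and the lithiated dihydropyran A9, which combine to the 4-hydroxycyclobutenone A7. Forward, heating A7 would open it to a dienylketene that closes onto C8a and tautomerises to A6, (2S)-4-(tert-butyldimethylsilyloxy)-6,7-dimethoxy-2-(4-methoxyphenyl)chromane-5,8-diol. Methylation, desilylation and oxidation at C4 would follow.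
- For: the substitution pattern of ring A is dictated by the annulation, the hydroquinone appears without an oxidant, and the phenols of A6 are methylated while C4 is still an alcohol, so ring C cannot open by β-elimination. On that last point it is stronger than the chosen plan.
- Against: A9 needs an enantiopure, halogenated 2-aryl-dihydropyran that takes several steps to build. A second stereocenter at C4 is carried only to be erased. The thermolysis runs above 100 °C on a substrate with a p-methoxybenzylic enol ether bond. Three steps follow the key step.
- It is the longest of the four plans; the chosen plan buys ring A ready-made and spends its steps on the side chain.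

Key step: step 9

Remark on the chemistry: 1 and 5 are taken as purchased, and the (R)-diphosphine in step 1 is assumed to show the same facial sense as with other β-keto esters, which corresponds to the (S)-carbinol here.

## Route

Step 1
Reactants: 1 methyl 3-(4-methoxyphenyl)-3-oxopropanoate
Product: 2 methyl (S)-3-hydroxy-3-(4-methoxyphenyl)propanoate
Conditions: [RuCl(p-cymene)((R)-SEGPHOS)]Cl (0.5 mol %), H2 (30 bar), MeOH, 60 °C
Reagents that add atoms: none
Why: Noyori asymmetric hydrogenation of a β-keto ester; the ketone and ester oxygens chelate divalent ruthenium and the (R)-biaryl diphosphine leaves open the face that turns acetoacetates into (R)-3-hydroxybutanoates, which reads (S) here because the aryl group outranks CH2CO2Me. This step sets the carbon that becomes C2 of the target.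

Step 2
Reactants: 2 methyl (S)-3-hydroxy-3-(4-methoxyphenyl)propanoate
Product: 3 methyl (S)-3-(tert-butyldimethylsilyloxy)-3-(4-methoxyphenyl)propanoate
Conditions: TBSCl, imidazole, DMF, 23 °C
Reagents that add atoms: tert-butyldimethylsilyl chloride, CC(C)(C)[Si](C)(C)Cl
Why: Standard silylation of a secondary alcohol; the silyl ether keeps the hydroxyl inert towards the aryllithium of step 6 and the oxidant of step 7 and blocks retro-aldol cleavage.

Step 3
Reactants: 3 methyl (S)-3-(tert-butyldimethylsilyloxy)-3-(4-methoxyphenyl)propanoate
Product: 4 (S)-3-(tert-butyldimethylsilyloxy)-N-methoxy-N-methyl-3-(4-methoxyphenyl)propanamide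
Conditions: MeNH(OMe)·HCl, i-PrMgCl, THF, −20 → 0 °C
Reagents that add atoms: N,O-dimethylhydroxylamine hydrochloride, CNOC.Cl
Why: Weinreb amide formation by aminolysis of the ester with the chloromagnesium amide made in the flask; this amide is a good nucleophile and a poor base, so addition should outrun enolisation and β-elimination of the silyloxy group.

Step 4
Reactants: 5 1,2,3,4-tetramethoxybenzene
Product: 8 2,3,4,5-tetramethoxyphenol, via 2,3,4,5-tetramethoxyphenyllithium 6 (not isolated), via dimethyl 2,3,4,5-tetramethoxyphenylboronate 7 (not isolated)
Conditions: n-BuLi, TMEDA, THF, 0 °C; B(OMe)3, −78 → 23 °C; 30% H2O2, AcOH, 0 → 23 °C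
Reagents that add atoms: hydrogen peroxide, OO (the new oxygen of 8); for the intermediates only, n-butyllithium, [Li]CCCC (lithium of 6) and trimethyl borate, COB(OC)OC (boron and its two methoxy groups in 7)
Why: Directed ortho-lithiation beside a methoxy group (the two free positions of 5 are equivalent), borylation, and oxidative migration of the aryl group from boron to oxygen (hydroxydeboronation).

Step 5
Reactants: 8 2,3,4,5-tetramethoxyphenol
Product: 9 pentamethoxybenzene
Conditions: MeI, K2CO3, acetone, reflux
Reagents that add atoms: iodomethane, CI
Why: Williamson ether synthesis on an unhindered, non-chelated phenol.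

Step 6
Reactants: 9 pentamethoxybenzene; 4 (S)-3-(tert-butyldimethylsilyloxy)-N-methoxy-N-methyl-3-(4-methoxyphenyl)propanamide
Product: 12 (S)-3-(tert-butyldimethylsilyloxy)-3-(4-methoxyphenyl)-1-(2,3,4,5,6-pentamethoxyphenyl)propan-1-one, via pentamethoxyphenyllithium 10 (not isolated), via lithium hemiaminal alkoxide 11 (not isolated)
Conditions: 9, n-BuLi, THF, 0 °C; then 4, −78 → −20 °C; AcOH quench
Reagents that add atoms: n-butyllithium, [Li]CCCC (supplies only the lithium of intermediates 10 and 11; no atoms in 12)
Why: The only C–H bond of 9 lies between two methoxy groups and is lithiated cleanly; addition of 10 to the Weinreb amide gives the chelated adduct 11, which releases the ketone only on quenching, so no second addition can occur. The stereocenter is remote from the reacting carbon and is not affected.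

Step 7
Reactants: 12 (S)-3-(tert-butyldimethylsilyloxy)-3-(4-methoxyphenyl)-1-(2,3,4,5,6-pentamethoxyphenyl)propan-1-one
Product: 13 (S)-2-[3-(tert-butyldimethylsilyloxy)-3-(4-methoxyphenyl)propanoyl]-3,5,6-trimethoxy-1,4-benzoquinone
Conditions: (NH4)2Ce(NO3)6 (2.2 equiv), MeCN–H2O 3:1, 0 °C, 10 min
Reagents that add atoms: water, O
Why: Oxidative demethylation of a para-dimethoxyarene by tetravalent cerium; the pentaoxygenated ring is oxidised well before the anisyl ring, water attacks two para methoxy-bearing carbons and methanol leaves. The two para pairs of 12 are related by the mirror plane through the acyl-bearing carbon, so either gives the same quinone.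

Step 8
Reactants: 13 (S)-2-[3-(tert-butyldimethylsilyloxy)-3-(4-methoxyphenyl)propanoyl]-3,5,6-trimethoxy-1,4-benzoquinone
Product: 14 (S)-2-[3-hydroxy-3-(4-methoxyphenyl)propanoyl]-3,5,6-trimethoxy-1,4-benzoquinone
Conditions: HF·pyridine, THF, 0 → 23 °C
Reagents that add atoms: none
Why: Fluoride-driven cleavage of the Si–O bond under anhydrous, weakly acidic conditions, which spare the base-sensitive methoxyquinone and give water no chance to attack the activated methoxy carbon. Any closure to 16 that begins here is productive and is carried into step 9.

Step 9
Reactants: 14 (S)-2-[3-hydroxy-3-(4-methoxyphenyl)propanoyl]-3,5,6-trimethoxy-1,4-benzoquinone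
Product: 16 (S)-6,7-dimethoxy-2-(4-methoxyphenyl)-2,3-dihydro-4H-chromene-4,5,8-trione, via 8a-methoxy ketal adduct 15 (not isolated)
Conditions: PPTS (0.1 equiv), 4 Å MS, CH2Cl2, 0 → 23 °C
Reagents that add atoms: none
Why: The carbinol oxygen adds in conjugate fashion to C8a of the quinone, the methoxy-bearing carbon that is β to both the C5 quinone carbonyl and the C4 side-chain ketone, to give the mixed ketal 15, which then loses methanol and restores the quinone as 16. PPTS only activates the enedione by hydrogen bonding and shuttles protons, and the sieves take up the methanol so that the exchange cannot run backwards. The closest known reaction type is the exchange of alkoxy groups on alkoxy-1,4-benzoquinones and other vinylogous esters by alcohols through addition–elimination, carried out here within one molecule in the manner of an oxa-Michael chromanone closure. Ring C closes in the 6-endo-trig mode, because the attacked C4a=C8a double bond lies inside the new six-membered ring. No lasting stereocenter is created (C8a of 15 is transient and both epimers give the same 16), and C2 keeps its (S) configuration because its C–O bond is never broken, the oxygen being the nucleophile. Site selectivity is needed against the methoxy carbons C6 and C7 and is secured by the tether, which could reach them only through meta- or para-bridged rings; addition to the C5 carbonyl gives at most a reversible hemiketal that drains back. Chemoselectivity is needed against dehydration of the β-hydroxy ketone and is secured by the absence of base and of strong acid at or below room temperature.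

Step 10
Reactants: 16 (S)-6,7-dimethoxy-2-(4-methoxyphenyl)-2,3-dihydro-4H-chromene-4,5,8-trione
Product: 17 (S)-5,8-dihydroxy-6,7-dimethoxy-2-(4-methoxyphenyl)chroman-4-one
Conditions: Na2S2O4, EtOAc–H2O, 23 °C, Ar; used crude
Reagents that add atoms: none
Why: Two-electron reduction of the quinone by sodium dithionite, which leaves the C4 ketone alone. It also turns O1 from a vinylogous ester oxygen into an ordinary aryl ether oxygen, which makes the C2–O1 bond much less prone to ionise, so 16 is reduced promptly.

Step 11
Reactants: 17 (S)-5,8-dihydroxy-6,7-dimethoxy-2-(4-methoxyphenyl)chroman-4-one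
Product: 18 (2S)-5,6,7,8,4'-pentamethoxyflavanone
Conditions: MeI, K2CO3, degassed DMF, 0 → 23 °C, Ar
Reagents that add atoms: iodomethane, CI
Why: Double Williamson methylation; the free 8-OH should react first and the 5-OH, hydrogen-bonded to the C4 carbonyl, second. A weak base at ambient temperature under argon is chosen to limit E1cB opening of ring C and reoxidation of the hydroquinone.

## Compound list

1 | methyl 3-(4-methoxyphenyl)-3-oxopropanoate | COC(=O)CC(=O)c1ccc(OC)cc1 | starting material
2 | methyl (S)-3-hydroxy-3-(4-methoxyphenyl)propanoate | COc1ccc([C@@H](O)CC(=O)OC)cc1 | intermediate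
3 | methyl (S)-3-(tert-butyldimethylsilyloxy)-3-(4-methoxyphenyl)propanoate | COc1ccc([C@@H](O[Si](C)(C)C(C)(C)C)CC(=O)OC)cc1 | intermediate
4 | (S)-3-(tert-butyldimethylsilyloxy)-N-methoxy-N-methyl-3-(4-methoxyphenyl)propanamide | COc1ccc([C@@H](O[Si](C)(C)C(C)(C)C)CC(=O)N(C)OC)cc1 | intermediate
5 | 1,2,3,4-tetramethoxybenzene | COc1ccc(OC)c(OC)c1OC | starting material
6 | 2,3,4,5-tetramethoxyphenyllithium | [Li]c1cc(OC)c(OC)c(OC)c1OC | intermediate
7 | dimethyl 2,3,4,5-tetramethoxyphenylboronate | COB(OC)c1cc(OC)c(OC)c(OC)c1OC | intermediate
8 | 2,3,4,5-tetramethoxyphenol | COc1cc(O)c(OC)c(OC)c1OC | intermediate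
9 | pentamethoxybenzene | COc1cc(OC)c(OC)c(OC)c1OC | intermediate
10 | pentamethoxyphenyllithium | [Li]c1c(OC)c(OC)c(OC)c(OC)c1OC | intermediate
11 | lithium (3S)-3-(tert-butyldimethylsilyloxy)-1-[methoxy(methyl)amino]-3-(4-methoxyphenyl)-1-(pentamethoxyphenyl)propan-1-olate (C1 epimers) | COc1ccc([C@@H](O[Si](C)(C)C(C)(C)C)CC([O-])(N(C)OC)c2c(OC)c(OC)c(OC)c(OC)c2OC)cc1.[Li+] | intermediate
12 | (S)-3-(tert-butyldimethylsilyloxy)-3-(4-methoxyphenyl)-1-(2,3,4,5,6-pentamethoxyphenyl)propan-1-one | COc1ccc([C@@H](O[Si](C)(C)C(C)(C)C)CC(=O)c2c(OC)c(OC)c(OC)c(OC)c2OC)cc1 | intermediate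
13 | (S)-2-[3-(tert-butyldimethylsilyloxy)-3-(4-methoxyphenyl)propanoyl]-3,5,6-trimethoxy-1,4-benzoquinone | COc1ccc([C@@H](O[Si](C)(C)C(C)(C)C)CC(=O)C2=C(OC)C(=O)C(OC)=C(OC)C2=O)cc1 | intermediate
14 | (S)-2-[3-hydroxy-3-(4-methoxyphenyl)propanoyl]-3,5,6-trimethoxy-1,4-benzoquinone | COc1ccc([C@@H](O)CC(=O)C2=C(OC)C(=O)C(OC)=C(OC)C2=O)cc1 | intermediate
15 | (2S)-5-hydroxy-6,7,8a-trimethoxy-2-(4-methoxyphenyl)-2,3-dihydro-4H-chromene-4,8(8aH)-dione (C8a epimers) | COc1ccc([C@@H]2CC(=O)C3=C(O)C(OC)=C(OC)C(=O)C3(OC)O2)cc1 | intermediate
16 | (S)-6,7-dimethoxy-2-(4-methoxyphenyl)-2,3-dihydro-4H-chromene-4,5,8-trione | COc1ccc([C@@H]2CC(=O)C3=C(O2)C(=O)C(OC)=C(OC)C3=O)cc1 | intermediate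
17 | (S)-5,8-dihydroxy-6,7-dimethoxy-2-(4-methoxyphenyl)chroman-4-one | COc1ccc([C@@H]2CC(=O)c3c(O)c(OC)c(OC)c(O)c3O2)cc1 | intermediate
18 | (2S)-5,6,7,8,4'-pentamethoxyflavanone | COc1ccc([C@@H]2CC(=O)c3c(OC)c(OC)c(OC)c(OC)c3O2)cc1 | target

## Step count and least certain steps

Total step count: 11. Longest linear sequence: 9 steps (steps 1, 2, 3, 6, 7, 8, 9, 10, 11, from 1 to 18); the ring A branch (steps 4 and 5) joins at step 6.

**Step 9 (key step).**
- Risk: dehydration of the β-hydroxy ketone before the hydroxyl has added, either by ionisation at the p-methoxybenzylic carbon or through the enol.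
- Risk: slow turnover, because the methoxy group at C8a donates into the enedione and lowers the electrophilicity of that carbon.
- Risk: heterolysis of the C2–O1 bond of the product, where O1 has become a good leaving group, which would erode the configuration.
- Fallback (sets out from 5 and 4, returns at 17): the closure is changed from substitution at a methoxy-bearing carbon to plain conjugate addition at an unsubstituted quinone carbon. Aryllithium 6, made from 5 as in step 4, is acylated with 4 to give (S)-3-(tert-butyldimethylsilyloxy)-3-(4-methoxyphenyl)-1-(2,3,4,5-tetramethoxyphenyl)propan-1-one F1. This ketone has only one para pair of methoxy groups, so (NH4)2Ce(NO3)6 should give (S)-2-[3-(tert-butyldimethylsilyloxy)-3-(4-methoxyphenyl)propanoyl]-5,6-dimethoxy-1,4-benzoquinone F2. HF·pyridine then frees (S)-2-[3-hydroxy-3-(4-methoxyphenyl)propanoyl]-5,6-dimethoxy-1,4-benzoquinone F3. Its hydroxyl adds to the unsubstituted carbon beside the acyl group (oxa-Michael addition to an acylquinone), and enolisation delivers hydroquinone 17 directly. A wash with Na2S2O4 returns any material oxidised by unreacted quinone. This path also bypasses steps 4, 5 and 10.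

**Step 7.**
- Risk: competing one-electron oxidation of the anisyl ring with cleavage at the benzylic carbon, because the acyl group raises the oxidation potential of the pentaoxygenated ring towards that of ring B.
- Risk: oxidation across an ortho pair of methoxy groups.
- Risk: hydrolysis of the activated methoxy group in the acidic aqueous medium.
- Fallback (sets out from 8 and 4, returns at 13): one oxygen is differentiated beforehand so that a phenol, not an aryl ether, is oxidised. Phenol 8 is protected with MOMCl and i-Pr2NEt as 1,2,3,4-tetramethoxy-5-(methoxymethoxy)benzene F4. Lithiation between the two oxygens with n-BuLi gives 2-(methoxymethoxy)-3,4,5,6-tetramethoxyphenyllithium F5, which is acylated with 4 to (S)-3-(tert-butyldimethylsilyloxy)-1-[2-(methoxymethoxy)-3,4,5,6-tetramethoxyphenyl]-3-(4-methoxyphenyl)propan-1-one F6. ZnBr2 and n-PrSH in CH2Cl2 should remove the aryl acetal while the silyl ether stays, giving (S)-3-(tert-butyldimethylsilyloxy)-1-(2-hydroxy-3,4,5,6-tetramethoxyphenyl)-3-(4-methoxyphenyl)propan-1-one F7. This is a para-methoxyphenol, which PhI(OAc)2 in aqueous MeCN should oxidise to quinone 13 at a potential the anisyl ring does not reach.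

**Step 6.**
- Risk: deprotonation next to the amide carbonyl by the hindered, doubly ortho-substituted aryllithium, followed by β-elimination of the silyloxy group.
- Risk: slow addition for steric reasons.
- Fallback (sets out from 3 and 9, returns at 12): the electrophile is changed to an aldehyde, which adds organolithiums faster than it enolises. Ester 3 is reduced with i-Bu2AlH at −78 °C to (S)-3-(tert-butyldimethylsilyloxy)-3-(4-methoxyphenyl)propanal F8. Aryllithium 10 adds at −78 °C to give (3S)-3-(tert-butyldimethylsilyloxy)-3-(4-methoxyphenyl)-1-(2,3,4,5,6-pentamethoxyphenyl)propan-1-ol F9 as C1 epimers, and Dess–Martin periodinane oxidises both epimers to ketone 12.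

**Step 11.**
- Risk: base-induced opening of ring C by retro-oxa-Michael elimination and reclosure, which would erode the configuration at C2.
- Risk: incomplete methylation of the chelated 5-OH.
- Risk: reoxidation of the hydroquinone by air.
- Fallback (sets out from 17, returns at 18): the carbonyl that makes ring opening possible is removed for the duration of the methylation. NaBH4 in MeOH–THF at 0 °C reduces the C4 ketone of 17 to (2S)-6,7-dimethoxy-2-(4-methoxyphenyl)chromane-4,5,8-triol F10 (C4 epimers). With MeI and K2CO3 the two phenols are methylated to (2S)-5,6,7,8-tetramethoxy-2-(4-methoxyphenyl)chroman-4-ol F11, and Dess–Martin periodinane restores the ketone to give 18.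

## Further compounds

F1 | step 9 | (S)-3-(tert-butyldimethylsilyloxy)-3-(4-methoxyphenyl)-1-(2,3,4,5-tetramethoxyphenyl)propan-1-one | COc1ccc([C@@H](O[Si](C)(C)C(C)(C)C)CC(=O)c2cc(OC)c(OC)c(OC)c2OC)cc1
F2 | step 9 | (S)-2-[3-(tert-butyldimethylsilyloxy)-3-(4-methoxyphenyl)propanoyl]-5,6-dimethoxy-1,4-benzoquinone | COc1ccc([C@@H](O[Si](C)(C)C(C)(C)C)CC(=O)C2=CC(=O)C(OC)=C(OC)C2=O)cc1
F3 | step 9 | (S)-2-[3-hydroxy-3-(4-methoxyphenyl)propanoyl]-5,6-dimethoxy-1,4-benzoquinone | COc1ccc([C@@H](O)CC(=O)C2=CC(=O)C(OC)=C(OC)C2=O)cc1
F4 | step 7 | 1,2,3,4-tetramethoxy-5-(methoxymethoxy)benzene | COCOc1cc(OC)c(OC)c(OC)c1OC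
F5 | step 7 | 2-(methoxymethoxy)-3,4,5,6-tetramethoxyphenyllithium | [Li]c1c(OCOC)c(OC)c(OC)c(OC)c1OC
F6 | step 7 | (S)-3-(tert-butyldimethylsilyloxy)-1-[2-(methoxymethoxy)-3,4,5,6-tetramethoxyphenyl]-3-(4-methoxyphenyl)propan-1-one | COc1ccc([C@@H](O[Si](C)(C)C(C)(C)C)CC(=O)c2c(OCOC)c(OC)c(OC)c(OC)c2OC)cc1
F7 | step 7 | (S)-3-(tert-butyldimethylsilyloxy)-1-(2-hydroxy-3,4,5,6-tetramethoxyphenyl)-3-(4-methoxyphenyl)propan-1-one | COc1ccc([C@@H](O[Si](C)(C)C(C)(C)C)CC(=O)c2c(O)c(OC)c(OC)c(OC)c2OC)cc1
F8 | step 6 | (S)-3-(tert-butyldimethylsilyloxy)-3-(4-methoxyphenyl)propanal | COc1ccc([C@@H](O[Si](C)(C)C(C)(C)C)CC=O)cc1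
F9 | step 6 | (3S)-3-(tert-butyldimethylsilyloxy)-3-(4-methoxyphenyl)-1-(2,3,4,5,6-pentamethoxyphenyl)propan-1-ol (C1 epimers) | COc1ccc([C@@H](O[Si](C)(C)C(C)(C)C)CC(O)c2c(OC)c(OC)c(OC)c(OC)c2OC)cc1
F10 | step 11 | (2S)-6,7-dimethoxy-2-(4-methoxyphenyl)chromane-4,5,8-triol (C4 epimers) | COc1ccc([C@@H]2CC(O)c3c(O)c(OC)c(OC)c(O)c3O2)cc1
F11 | step 11 | (2S)-5,6,7,8-tetramethoxy-2-(4-methoxyphenyl)chroman-4-ol (C4 epimers) | COc1ccc([C@@H]2CC(O)c3c(OC)c(OC)c(OC)c(OC)c3O2)cc1
A1 | alternative 1 | (2S)-4-(tert-butyldimethylsilyloxy)-5,6,7,8-tetramethoxy-2-(4-methoxyphenyl)-2H-chromene | COc1ccc([C@@H]2C=C(O[Si](C)(C)C(C)(C)C)c3c(OC)c(OC)c(OC)c(OC)c3O2)cc1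
A2 | alternative 1 | tert-butyldimethyl{1-[2,3,4,5-tetramethoxy-6-[(1S)-1-(4-methoxyphenyl)prop-2-enoxy]phenyl]ethenoxy}silane | COc1ccc([C@H](C=C)Oc2c(OC)c(OC)c(OC)c(OC)c2C(=C)O[Si](C)(C)C(C)(C)C)cc1
A3 | alternative 2 | (2S)-4,5,6,7,8-pentamethoxy-2-(4-methoxyphenyl)chromane (C4 epimers) | COc1ccc([C@@H]2CC(OC)c3c(OC)c(OC)c(OC)c(OC)c3O2)cc1
A4 | alternative 2 | 2-(dimethoxymethyl)-3,4,5,6-tetramethoxyphenol | COC(OC)c1c(O)c(OC)c(OC)c(OC)c1OC
A5 | alternative 2 | 4-methoxystyrene | C=Cc1ccc(OC)cc1
A6 | alternative 3 | (2S)-4-(tert-butyldimethylsilyloxy)-6,7-dimethoxy-2-(4-methoxyphenyl)chromane-5,8-diol (C4 epimers) | COc1ccc([C@@H]2CC(O[Si](C)(C)C(C)(C)C)c3c(O)c(OC)c(OC)c(O)c3O2)cc1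
A7 | alternative 3 | 4-[(2S)-4-(tert-butyldimethylsilyloxy)-2-(4-methoxyphenyl)-3,4-dihydro-2H-pyran-5-yl]-4-hydroxy-2,3-dimethoxycyclobut-2-en-1-one | COc1ccc([C@@H]2CC(O[Si](C)(C)C(C)(C)C)C(C3(O)C(OC)=C(OC)C3=O)=CO2)cc1
A8 | alternative 3 | dimethyl squarate (3,4-dimethoxycyclobut-3-ene-1,2-dione) | COC1=C(OC)C(=O)C1=O
A9 | alternative 3 | (2S)-4-(tert-butyldimethylsilyloxy)-2-(4-methoxyphenyl)-3,4-dihydro-2H-pyran-5-yllithium | COc1ccc([C@@H]2CC(O[Si](C)(C)C(C)(C)C)C([Li])=CO2)cc1
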